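**Retrosynthetic overview**

1. Numbering: hexahydrofuro[3,2-b]furan-2-one core O1, C2(=O), C3, C3a, O4, C5, C6, C6a; benzylic carbon C1′. The C1′–OAr bond is cut last (Mitsunobu inversion with the 7-hydroxyl of (S)-pinocembrin), then C1′–Ph (Felkin–Anh addition of a phenyltitanium reagent to the C5 aldehyde).
2. The γ-lactone (O1–C2–C3–C3a–C6a) is cut at O1–C6a: Mitsunobu lactonisation with inversion of a trans hydroxy acid, whose C6a hydroxyl comes from a C6a–Si bond oxidised with retention.
3. Feature carrying the strategy: the tetrahydrofuran ring O4–C5–C6–C6a–C3a, with stereocentres at C3a, C5 and C6a and an unsubstituted C6 methylene between C5 and C6a. It is cut at C5–C6 and O4–C3a into benzyloxyacetaldehyde (O4, C5) and a three-carbon α-chiral allylsilane (C6, C6a, C3a) whose silicon, after a 1,2-shift to C6a, is the latent O1.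
4. The allylsilane is made from 5,6-dihydro-2H-pyran-2-one by enantioselective conjugate silylation, selenolate opening of the lactone and selenoxide elimination; this avoids exposing a pent-3-enoate with an allylic leaving group to alkoxide base, where 1,4-elimination would threaten.
5. Ring order: tetrahydrofuran first (step 4), γ-lactone second (step 7); the chromanone of pinocembrin is bought intact.

Key step: step 4

Assumption: the facial sense of the silyl transfer in step 1 is taken by analogy with aryl transfer under the same Rh–BINAP catalysis, so that (R)-BINAP is assumed to give the R lactone; if the first batch shows the opposite sense, (S)-BINAP is used.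

**Route**

Step 1
Reactants: 1 5,6-dihydro-2H-pyran-2-one; 2 (dimethylphenylsilyl)boronic acid pinacol ester
Product: 3 (R)-4-[dimethyl(phenyl)silyl]oxan-2-one
Conditions: [Rh(cod)2]OTf (5 mol%), (R)-BINAP, Et3N, 1,4-dioxane/H2O 10:1, 50 °C
Reagents that add atoms: none
Why: Rhodium-catalysed enantioselective conjugate silyl transfer from the Si–B reagent (the silyl counterpart of the Hayashi–Miyaura 1,4-addition) to the cis-locked unsaturated lactone, with water as proton source; the chiral Rh–BINAP silyl complex selects one face of C4 and so sets the only stereocentre, the future silane centre.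

Step 2
Reactants: 3 (R)-4-[dimethyl(phenyl)silyl]oxan-2-one
Product: 5 methyl (S)-3-[dimethyl(phenyl)silyl]-5-(phenylselanyl)pentanoate, via sodium carboxylate 4 (not isolated)
Conditions: PhSeH, NaH, DMF, 0 °C to rt; 3, 100 °C; then MeI, rt
Reagents that add atoms: benzeneselenol, [SeH]c1ccccc1; iodomethane, CI
Why: SN2 opening of the δ-lactone at its O–CH2 carbon by the soft selenolate (alkyl–oxygen cleavage) should give the carboxylate, which is O-methylated in the same flask; the silane stereocentre is not touched and only its descriptor changes.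

Step 3
Reactants: 5 methyl (S)-3-[dimethyl(phenyl)silyl]-5-(phenylselanyl)pentanoate
Product: 7 methyl (S)-3-[dimethyl(phenyl)silyl]pent-4-enoate, via selenoxide 6 (not isolated)
Conditions: H2O2 (30% aq.), pyridine, CH2Cl2, 0 °C to 40 °C
Reagents that add atoms: none
Why: Selenoxide syn-elimination can take a hydrogen only from C4 and should therefore give the terminal alkene next to the unchanged silane stereocentre, while pyridine and excess peroxide keep the selenenic acid from adding to the allylsilane.

Step 4
Reactants: 7 methyl (S)-3-[dimethyl(phenyl)silyl]pent-4-enoate; 8 benzyloxyacetaldehyde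
Product: 9 methyl 2-[(2R,3S,5S)-5-[(benzyloxy)methyl]-3-[dimethyl(phenyl)silyl]oxolan-2-yl]acetate (2,5-trans; silicon trans to the acetate arm)
Conditions: SnCl4 (1.05 equiv), 8, CH2Cl2, 4 Å MS, −78 °C; then 7, −78 to −45 °C; aq. NaHCO3
Reagents that add atoms: none
Why: The alkene terminus of 7 attacks the carbonyl carbon of the SnCl4 chelate of 8 on the face anti to silicon (SE2′-type addition), forming C5–C6 and a β-silyl cation at C6a; silicon then bridges and moves from C3a to C6a, and the SnCl4-bound alkoxide opens the siliranium ion at C3a from the face opposite silicon, forming O4–C3a. The closest known reaction type is the Lewis-acid-promoted (3+2) annulation of α-chiral allylsilanes bearing a β-ester arm with aldehydes, here in its chelation-controlled form with an α-benzyloxy aldehyde. The tetrahydrofuran closes by C–O bond formation at C3a with the breaking C3a–Si bond outside the new five-membered ring (5-exo-tet by the breaking bond, although both carbons of the siliranium end up in the ring). C3a is set by the silane stereocentre through inversion (S in 7 becomes 2R in 9), C6a by the suprafacial silyl shift in the conformer whose C3a–H eclipses the alkene so that silicon ends trans to the acetate arm, and C5 by the aldehyde face presented when the chelated C=O lies antiperiplanar to the alkene with the chelated CH2OBn arm on the side of the C6a hydrogen, away from the acetate arm. The step needs annulation over desilylative elimination and 2,5-trans over 2,5-cis; the bulky dimethylphenylsilyl group at low temperature should resist attack at silicon, and the rigid bidentate SnCl4 chelate between the aldehyde and benzyloxy oxygens should disfavour the synclinal arrangement that leads to the cis ring with monodentate Lewis acids.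

Step 5
Reactants: 9 methyl 2-[(2R,3S,5S)-5-[(benzyloxy)methyl]-3-[dimethyl(phenyl)silyl]oxolan-2-yl]acetate
Product: 10 methyl 2-[(2R,3S,5S)-5-[(benzyloxy)methyl]-3-hydroxyoxolan-2-yl]acetate
Conditions: KBr, AcOOH, NaOAc, AcOH, 0 °C to rt
Reagents that add atoms: peracetic acid, CC(=O)OO
Why: Fleming–Tamao oxidation, in which bromodesilylation of the phenyl group is followed by peracid oxidation with migration of carbon from silicon to oxygen, should turn the C–Si bond into C–OH with retention (hydroxyl trans to the acetate arm), the acetate buffer guarding against acid-induced β-elimination of the ring oxygen.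

Step 6
Reactants: 10 methyl 2-[(2R,3S,5S)-5-[(benzyloxy)methyl]-3-hydroxyoxolan-2-yl]acetate
Product: 11 2-[(2R,3S,5S)-5-[(benzyloxy)methyl]-3-hydroxyoxolan-2-yl]acetic acid
Conditions: LiOH, THF/H2O 3:1, 0 °C; then 1 M HCl to pH 3
Reagents that add atoms: lithium hydroxide, [Li+].[OH-]
Why: Ester saponification by hydroxide at the acyl carbon, run cold so that the β-alkoxy ester is not opened by a retro-oxa-Michael reaction, touches no stereocentre.

Step 7
Reactants: 11 2-[(2R,3S,5S)-5-[(benzyloxy)methyl]-3-hydroxyoxolan-2-yl]acetic acid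
Product: 12 (3aR,5S,6aR)-5-[(benzyloxy)methyl]tetrahydrofuro[3,2-b]furan-2(3H)-one
Conditions: PPh3, DIAD, THF, 0 °C to rt
Reagents that add atoms: none
Why: Intramolecular Mitsunobu esterification, in which the carboxylate displaces the alkoxyphosphonium group at the secondary carbinol carbon in a 5-exo-tet SN2 closure, brings O1 in with inversion at C6a and should give the cis-fused lactone, the retentive acyl-activation path being closed because a trans-fused bicyclo[3.3.0] lactone is too strained.

Step 8
Reactants: 12 (3aR,5S,6aR)-5-[(benzyloxy)methyl]tetrahydrofuro[3,2-b]furan-2(3H)-one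
Product: 13 (3aR,5S,6aR)-5-(hydroxymethyl)tetrahydrofuro[3,2-b]furan-2(3H)-one
Conditions: H2 (1 atm), Pd/C (10%), EtOAc, rt
Reagents that add atoms: none
Why: Hydrogenolysis of the benzyl ether over palladium leaves the lactone, the ring ether and all stereocentres untouched.

Step 9
Reactants: 13 (3aR,5S,6aR)-5-(hydroxymethyl)tetrahydrofuro[3,2-b]furan-2(3H)-one
Product: 14 (3aR,5S,6aR)-2-oxohexahydrofuro[3,2-b]furan-5-carbaldehyde
Conditions: TEMPO (cat.), PhI(OAc)2, CH2Cl2, rt
Reagents that add atoms: none
Why: Oxoammonium (TEMPO) oxidation of the primary alcohol stops at the aldehyde under non-basic conditions, so the α-alkoxy stereocentre C5 should not epimerise; the aldehyde is used crude.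

Step 10
Reactants: 14 (3aR,5S,6aR)-2-oxohexahydrofuro[3,2-b]furan-5-carbaldehyde; 15 phenylmagnesium bromide
Product: 16 (3aR,5S,6aR)-5-[(R)-hydroxy(phenyl)methyl]tetrahydrofuro[3,2-b]furan-2(3H)-one
Conditions: 15, ClTi(OiPr)3, THF, −78 °C; then 14, −78 to −20 °C; aq. NH4Cl
Reagents that add atoms: none
Why: Addition of the non-chelating PhTi(OiPr)3 to the α-alkoxy aldehyde under Felkin–Anh control, with the C5–O4 bond anti to the incoming phenyl group and attack past the C5 hydrogen, should favour the anti (R)-carbinol, and the reagent is chemoselective for the aldehyde over the lactone.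

Step 11
Reactants: 16 (3aR,5S,6aR)-5-[(R)-hydroxy(phenyl)methyl]tetrahydrofuro[3,2-b]furan-2(3H)-one; 17 (S)-pinocembrin
Product: 18 (3aR,5S,6aR)-5-[(S)-{[(2S)-5-hydroxy-4-oxo-2-phenyl-3,4-dihydro-2H-chromen-7-yl]oxy}(phenyl)methyl]tetrahydrofuro[3,2-b]furan-2(3H)-one
Conditions: PPh3, DIAD, THF, 0 °C to rt
Reagents that add atoms: none
Why: Mitsunobu etherification with the acidic 7-hydroxyl of 17 (the 5-hydroxyl is held in a hydrogen bond to the C4 carbonyl) displaces the benzylic alkoxyphosphonium group by SN2 and inverts C1′ from R to S, which should give the syn aryl ether of the target with the flavanone centre unchanged.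

**Compound list**

1 | 5,6-dihydro-2H-pyran-2-one | O=C1C=CCCO1 | starting material
2 | (dimethylphenylsilyl)boronic acid pinacol ester | CC1(C)OB([Si](C)(C)c2ccccc2)OC1(C)C | starting material
3 | (R)-4-[dimethyl(phenyl)silyl]oxan-2-one | O=C1C[C@@H](CCO1)[Si](C)(C)c2ccccc2 | intermediate
4 | sodium (S)-3-[dimethyl(phenyl)silyl]-5-(phenylselanyl)pentanoate (not isolated) | [Na+].[O-]C(=O)C[C@@H](CC[Se]c1ccccc1)[Si](C)(C)c1ccccc1 | intermediate
5 | methyl (S)-3-[dimethyl(phenyl)silyl]-5-(phenylselanyl)pentanoate | COC(=O)C[C@@H](CC[Se]c1ccccc1)[Si](C)(C)c1ccccc1 | intermediate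
6 | methyl (3S)-3-[dimethyl(phenyl)silyl]-5-(phenylseleninyl)pentanoate (selenoxide, both configurations at selenium, not isolated) | COC(=O)C[C@@H](CC[Se](=O)c1ccccc1)[Si](C)(C)c1ccccc1 | intermediate
7 | methyl (S)-3-[dimethyl(phenyl)silyl]pent-4-enoate | COC(=O)C[C@@H](C=C)[Si](C)(C)c1ccccc1 | intermediate
8 | benzyloxyacetaldehyde | O=CCOCc1ccccc1 | starting material
9 | methyl 2-[(2R,3S,5S)-5-[(benzyloxy)methyl]-3-[dimethyl(phenyl)silyl]oxolan-2-yl]acetate | COC(=O)C[C@H]1O[C@H](COCc2ccccc2)C[C@@H]1[Si](C)(C)c1ccccc1 | intermediate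
10 | methyl 2-[(2R,3S,5S)-5-[(benzyloxy)methyl]-3-hydroxyoxolan-2-yl]acetate | COC(=O)C[C@H]1O[C@H](COCc2ccccc2)C[C@@H]1O | intermediate
11 | 2-[(2R,3S,5S)-5-[(benzyloxy)methyl]-3-hydroxyoxolan-2-yl]acetic acid | OC(=O)C[C@H]1O[C@H](COCc2ccccc2)C[C@@H]1O | intermediate
12 | (3aR,5S,6aR)-5-[(benzyloxy)methyl]tetrahydrofuro[3,2-b]furan-2(3H)-one | O=C1C[C@H]2O[C@H](COCc3ccccc3)C[C@H]2O1 | intermediate
13 | (3aR,5S,6aR)-5-(hydroxymethyl)tetrahydrofuro[3,2-b]furan-2(3H)-one | O=C1C[C@H]2O[C@H](CO)C[C@H]2O1 | intermediate
14 | (3aR,5S,6aR)-2-oxohexahydrofuro[3,2-b]furan-5-carbaldehyde | O=C1C[C@H]2O[C@H](C=O)C[C@H]2O1 | intermediate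
15 | phenylmagnesium bromide | Br[Mg]c1ccccc1 | starting material
16 | (3aR,5S,6aR)-5-[(R)-hydroxy(phenyl)methyl]tetrahydrofuro[3,2-b]furan-2(3H)-one | O=C1C[C@H]2O[C@H]([C@H](O)c3ccccc3)C[C@H]2O1 | intermediate
17 | (S)-pinocembrin, (2S)-5,7-dihydroxy-2-phenyl-2,3-dihydro-4H-chromen-4-one | Oc1cc(O)c2c(c1)O[C@H](c1ccccc1)CC2=O | starting material
18 | (3aR,5S,6aR)-5-[(S)-{[(2S)-5-hydroxy-4-oxo-2-phenyl-3,4-dihydro-2H-chromen-7-yl]oxy}(phenyl)methyl]tetrahydrofuro[3,2-b]furan-2(3H)-one | O=C1C[C@H]2O[C@H]([C@@H](Oc3cc(O)c4c(c3)O[C@H](c3ccccc3)CC4=O)c3ccccc3)C[C@H]2O1 | target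

**Totals and risks**

Total step count: 11. Longest linear sequence: 11 steps (1 to 18).

Steps most likely to fail:

Step 4. Loss of silicon from the β-silyl cation (attack of chloride at silicon) may outrun the 1,2-shift and ring closure and give simple allylation. The unsubstituted alkene terminus also gives little conformational bias, so the 2,5-trans and silicon-trans-to-arm selectivities may erode. The fallback closes the tetrahydrofuran by iodoetherification instead and needs no silicon. It sets out from 8: asymmetric allylboration with the antipode of B-allyldiisopinocampheylborane that delivers the S alcohol (Et2O, −78 °C; NaOH, H2O2 work-up) should give (S)-1-(benzyloxy)pent-4-en-2-ol F1. Cross-metathesis of F1 with methyl but-3-enoate (second-generation Grubbs catalyst, CH2Cl2, 40 °C) should give mainly methyl (3E,6S)-7-(benzyloxy)-6-hydroxyhept-3-enoate F2. 5-Endo iodoetherification (I2, NaHCO3, MeCN, 0 °C), anti across the E-alkene and expected to favour the 2,5-trans ring, should give methyl 2-[(2R,3S,5S)-5-[(benzyloxy)methyl]-3-iodooxolan-2-yl]acetate F3. Saponification (LiOH, aq. THF) gives lithium 2-[(2R,3S,5S)-5-[(benzyloxy)methyl]-3-iodooxolan-2-yl]acetate F4, whose carboxylate displaces iodide with inversion on warming in DMF; the route is rejoined at 12.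

Step 10. O4 can chelate the metal and reverse the Felkin–Anh preference, so facial selectivity at the aldehyde may be poor. The fallback sets the carbinol by reduction instead of addition. It sets out from 14: PhMgBr (1.05 equiv, THF, −78 °C), used without regard to selectivity, gives (3aR,5S,6aR)-5-[hydroxy(phenyl)methyl]tetrahydrofuro[3,2-b]furan-2(3H)-one as a mixture of carbinol epimers F5. Dess–Martin periodinane (CH2Cl2, NaHCO3) gives (3aR,5S,6aR)-5-benzoyltetrahydrofuro[3,2-b]furan-2(3H)-one F6. Chelation-controlled reduction with Zn(BH4)2 (Et2O, −30 °C), with hydride entering the zinc chelate of the ketone oxygen and O4 past the C5 hydrogen, should give the anti alcohol; the route is rejoined at 16.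

Step 11. SN2 displacement at the hindered benzylic alkoxyphosphonium ion may be slow, so that elimination toward C5 or ionisation with loss of inversion competes, and the basic betaine may open the flavanone ring and erode its C2 configuration. The fallback separates activation from substitution (Williamson ether synthesis). It sets out from 16: MsCl, Et3N (CH2Cl2, −20 °C) gives (R)-[(3aR,5S,6aR)-2-oxohexahydrofuro[3,2-b]furan-5-yl](phenyl)methyl methanesulfonate F7. K2CO3 in DMF at rt converts 17 into potassium (2S)-5-hydroxy-4-oxo-2-phenyl-3,4-dihydro-2H-chromen-7-olate F8, which displaces the sulfonate with inversion; the route is rejoined at 18.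

Further compounds
F1 | step 4 | (S)-1-(benzyloxy)pent-4-en-2-ol | C=CC[C@H](O)COCc1ccccc1
F2 | step 4 | methyl (3E,6S)-7-(benzyloxy)-6-hydroxyhept-3-enoate | COC(=O)C/C=C/C[C@H](O)COCc1ccccc1
F3 | step 4 | methyl 2-[(2R,3S,5S)-5-[(benzyloxy)methyl]-3-iodooxolan-2-yl]acetate | COC(=O)C[C@H]1O[C@H](COCc2ccccc2)C[C@@H]1I
F4 | step 4 | lithium 2-[(2R,3S,5S)-5-[(benzyloxy)methyl]-3-iodooxolan-2-yl]acetate | [Li+].[O-]C(=O)C[C@H]1O[C@H](COCc2ccccc2)C[C@@H]1I
F5 | step 10 | (3aR,5S,6aR)-5-[hydroxy(phenyl)methyl]tetrahydrofuro[3,2-b]furan-2(3H)-one, mixture of carbinol epimers | O=C1C[C@H]2O[C@H](C(O)c3ccccc3)C[C@H]2O1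
F6 | step 10 | (3aR,5S,6aR)-5-benzoyltetrahydrofuro[3,2-b]furan-2(3H)-one | O=C1C[C@H]2O[C@H](C(=O)c3ccccc3)C[C@H]2O1
F7 | step 11 | (R)-[(3aR,5S,6aR)-2-oxohexahydrofuro[3,2-b]furan-5-yl](phenyl)methyl methanesulfonate | O=C1C[C@H]2O[C@H]([C@H](OS(C)(=O)=O)c3ccccc3)C[C@H]2O1
F8 | step 11 | potassium (2S)-5-hydroxy-4-oxo-2-phenyl-3,4-dihydro-2H-chromen-7-olate | [K+].[O-]c1cc(O)c2c(c1)O[C@H](c1ccccc1)CC2=O
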